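The constants used here are made up; the run is a simulation.

The target is made by a chain that spends the partner, while the partner also decays on its own.

    initiator → 2 initiating radical (k1 = 1.74 × 10⁻⁴ s⁻¹)
    starting material + initiating radical → capped initiator + first chain carrier (k2 = 7.08 × 10⁵ M⁻¹ s⁻¹)
    partner + first chain carrier → target + second chain carrier (k3 = 31300 M⁻¹ s⁻¹)
    starting material + second chain carrier → released group + first chain carrier (k4 = 21500 M⁻¹ s⁻¹)
    2 second chain carrier → ended chains A (k5 = 1.7 × 10⁷ M⁻¹ s⁻¹)
    2 first chain carrier → ended chains B (k6 = 7.0 × 10⁸ M⁻¹ s⁻¹)
    partner → decomposed reagent (k7 = 1.73 × 10⁻⁴ s⁻¹)
    target ⇌ isomer of the product (K8 = 0.18, k8 = 3.93 × 10⁻⁴ s⁻¹)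

starting material 0.050 M; partner 0.0350 M; initiator 0.32 mM; time 15 h

1. why nothing more happens at 15 h, or that something still does (it is still moving / forward and back rates have come level / all of the starting material has reacted / the partner has run out first)
2. how much of the starting material has reacted by 15 h
3. how much target there is at 15 h, in percent of the starting material charged
4. how much isomer of the product there is at 15 h, in percent of the starting material charged
5. amount of target if the flask were left three thousand times as long, in percent of the starting material charged

- percent here means starting material units held: one ended chains B counts as two
- a step written with two of one species runs at k times the square of its concentration and takes two of it each time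
- the reaction counts as stopped when no species that holds the starting material changes by six tenths of a point or more over the second half of the time
- run time (flask): 15 h

First, what ends the chains? The constant for coupling of first chain carriers is 41.2 times that for second chain carriers, and with the two chain steps running level at the charges, the ratio of second to first carrier is near 1.02. So take first-carrier coupling as the chain end. Balancing it against initiation gives a first chain carrier level of 8.92 × 10⁻⁹ M at the start.

Second, who gets the partner? The chain takes it at a first-order rate a = 2.79 × 10⁻⁴ s⁻¹, and decay takes it at d = 1.73 × 10⁻⁴ s⁻¹, so the chain leads at the start. But the initiator dies at 1.74 × 10⁻⁴ s⁻¹, and the carrier level follows its square root, falling at half that pace. The chain therefore slows while decay does not. Taking the decay constants of initiator and partner as equal (1.74 × 10⁻⁴ s⁻¹ against 1.73 × 10⁻⁴ s⁻¹) and setting ρ = 2a/d = 3.23, integration gives the chain share φ, the fraction of charged partner that enters the chain: φ = 1 − (2/ρ)(1 − (1 − e^(−ρ))/ρ) = 56.5%. The partner charge does not appear in ρ.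

Third, where does the product go? Target and isomer of the product relax with a half-life of 0.0747 h, both ways together, far inside the run, so take them as settled at an isomer-to-target ratio of 0.18. The partner is the limiting reagent, and decay by itself would leave 0.00877% of it by the end, so this reckoning expects that the partner runs out first. Adding the capped initiator, conversion is 40.8%, target 33.5% and isomer 6.03%. With the partner down to that amount, long-time target stays at 33.5%.

The forecast says the partner has run out first, with conversion 39.8%, target 32.7%, isomer 5.9% and long-time target 32.7%. It has the chains “mostly ended by first-carrier coupling” and gives the chain about 55% of the partner, and its target stands a little below this reckoning.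

In the simulation, too, the partner has run out first, with conversion 40.7%, target 33.4%, isomer of the product 6.01% and long-time target 33.4%.

In this flask, 59.3% of the starting material stays unreacted while the partner stands at 0%. Decomposed reagent reaches 0.0153 M, so 56.3% of the partner charge in this flask entered the chain. The neighbour flask with 0.060 M of partner keeps ρ, so φ gives 0.0339 M of chain product, less than the starting material charged, and 57.4% of target. That neighbour flask gives 56.8% of target and 10.2% of isomer of the product.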